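The numbers in the tables are simulated with made-up constants; the scatter is artificial.

- Take the easy step first: in the flask below, product can grow no further than partner allows, so you can follow the partner pool (free partner plus dormant form) by watching product.

| flask | substrate | partner | reagent | remark | time |
|---|---|---|---|---|---|
| Wednesday's | 0.25 M | 0.90 equiv | 2.5 equiv | run made earlier |  |
| Friday's | 1 M | 0.90 equiv | 2.5 equiv | run made earlier |  |
| flask | 0.50 M | 0.900 equiv | 2.50 equiv |  | 25 h |

| run | time / h | open intermediate / % | product / % | substrate / % |
|---|---|---|---|---|
| Wednesday's | 0.333 | 63.4 | 10.0 | 29.6 |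
| Wednesday's | 1.33 | 71.2 | 26.2 | 2.7 |
| Wednesday's | 6.00 | 39.9 | 59.9 | 0 |
| Wednesday's | 30.0 | 12.5 | 88.0 | 0.3 |
| Friday's | 0.333 | 72.3 | 26.7 | 3.6 |
| Friday's | 1.33 | 41.6 | 59.0 | 0.1 |
| Friday's | 6.00 | 13.9 | 85.9 | 0 |
| Friday's | 30.0 | 9.0 | 88.3 | 0 |

(each reading ± 1 percentage point)

- the best time, 25 h at the latest, for open intermediate
- the amount of open intermediate, in percent of the substrate charged, at that time
- earliest time at which at least nineteen twentieths of that best amount are there
- latest time at which they still are

- My reckoning takes partner ⇌ dormant form as fast and at balance. Free partner is then a fixed share of the pool, and the pool decays pseudo-first-order, with rate constant k[reagent] for one lumped constant k.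
- On Wednesday's run, with substrate down to 2.7% at 1.33 h, the pool shrinks 2.12-fold between 1.33 h and 6.00 h. That gives the reading k = 1.67 × 10⁻⁴ M⁻¹ s⁻¹, and it carries the scatter of the readings.
- In the asked flask, the pool's half-life starts at 0.922 h. Then the reagent spent on substrate slows the rate 1.67-fold, and the reagent spent on partner slows it a further 2.50-fold.
- That leaves [reagent] = 0.300 M, so ln(2)/(k[reagent] at the end) comes to 3.84 h, and that is the late partner half-life.
- Held at that late rate for 25 h, the pool falls to 1.10% of its charge. Since [reagent] stands higher earlier, I expect less than that, with product near the partner charge.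
- The forecast, which reasons that “the kinetics are effectively bimolecular”, gives 73% at 0.5 h, with the window from 0.31 h to 0.75 h.
- The flask gives 74.7% at 0.432 h, with the window from 0.256 h to 0.730 h, so the forecast's best time is 1.16 times the simulated one. At 25.0 h, the slowest mode of the whole flask has a half-life of 3.43 h, against the late partner half-life of 3.84 h. Over the second half of the time allowed, the late partner half-life predicts a 9.55-fold fall, and free partner in the flask falls 12.8-fold, ending with product at 89.8%.

    substrate + reagent → open intermediate (k = 0.00210 M⁻¹ s⁻¹)
    reagent + partner → second intermediate (k = 3.90 × 10⁻⁴ M⁻¹ s⁻¹)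
    open intermediate + second intermediate → product (k = 0.0310 M⁻¹ s⁻¹)
    partner ⇌ dormant form (K = 1.10, k = 0.0320 s⁻¹)

- In the neighbouring flask with 0.540 equiv of partner and all else as in the recipe, the same reckoning gives a late half-life of 2.40 h, and held at that late rate, 0.0732% of the pool is left at 25 h.
- That neighbouring flask, computed, ends with 0.0098% of its partner free and product at 54.0%.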